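**Retrosynthetic overview**
- Target ⇐ global O-debenzylation of the octa-O-benzyl trimer ⇐ top C4–middle C8 bond from a (2S)-flavan-4-yl cation and the benzylated epiafzelechin-(4β→8)-epiafzelechin dimer.
- Dimer ⇐ key step: both pyran rings (C4–C4a bonds) and the C4–C8 interflavan bond made in one Au(III)/AgOTf operation from two acyclic aryl ethers, a terminal epoxide (bottom unit) and an α-hydroxy aldehyde (middle unit).
- Both acyclic partners ⇐ one threo aryl-ether epoxide ⇐ Mitsunobu inversion of an erythro epoxy alcohol with 3,5-bis(benzyloxy)phenol ⇐ Sharpless kinetic-resolution epoxidation ⇐ 4-(benzyloxy)benzaldehyde + vinylmagnesium bromide.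
- Top flavan-4-ol ⇐ transfer-hydrogenation kinetic resolution of the racemic flavanone ⇐ 4′-benzyloxy-2′-hydroxyacetophenone + 4-(benzyloxy)benzaldehyde.
- Ring order: top pyranone ring in its own branch; bottom and middle pyran rings together in the key step; no ring is formed after that.

Assumption: the SMILES is read as (2S)-7,4′-dihydroxyflavan-(4β→8)-epiafzelechin-(4β→8)-epiafzelechin (top 2S,4R; middle 2R,3R with 4β-aryl; bottom 2R,3R); reagents and catalysts are not numbered, and numbers follow first appearance in the forward route.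

**Step 1**
Reactants: 1 4-(benzyloxy)benzaldehyde
Product: 2 rac-1-[4-(benzyloxy)phenyl]prop-2-en-1-ol
Conditions: vinylMgBr (1.2 equiv), THF, 0 °C; then H2O
Reagents that add atoms: vinylmagnesium bromide C=C[Mg]Br
Why: Grignard 1,2-addition to the aldehyde gives the racemic aryl vinyl carbinol, the substrate class for Sharpless kinetic resolution.

**Step 2**
Reactants: 2 rac-1-[4-(benzyloxy)phenyl]prop-2-en-1-ol
Product: 3 (S)-[4-(benzyloxy)phenyl][(2R)-oxiran-2-yl]methanol (erythro)
Conditions: Ti(OiPr)4 (10 mol %), L-(+)-DIPT (15 mol %), t-BuOOH (0.5 equiv), 4 Å MS, CH2Cl2, −20 °C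
Reagents that add atoms: tert-butyl hydroperoxide CC(C)(C)OO
Why: Sharpless kinetic-resolution epoxidation epoxidises only (R)-2 on its matched face, giving the erythro epoxy alcohol (carbinol S, oxirane R) and leaving (S)-2; the oxirane centre becomes C3 and the carbinol becomes C2 after inversion.

**Step 3**
Reactants: 3 (S)-[4-(benzyloxy)phenyl][(2R)-oxiran-2-yl]methanol; 4 3,5-bis(benzyloxy)phenol
Product: 5 (2R)-2-{(R)-[3,5-bis(benzyloxy)phenoxy][4-(benzyloxy)phenyl]methyl}oxirane (threo)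
Conditions: PPh3, DIAD, toluene, 0 °C→rt
Reagents that add atoms: none
Why: Mitsunobu etherification proceeds by SN2 inversion at the benzylic carbinol (S→R), turning the erythro epoxy alcohol into the threo aryl ether whose two centres map onto the 2,3-cis (2R,3R) pattern of both epiafzelechin units.

**Step 4**
Reactants: 5 (2R)-2-{(R)-[3,5-bis(benzyloxy)phenoxy][4-(benzyloxy)phenyl]methyl}oxirane
Product: 6 (2R,3R)-3-[3,5-bis(benzyloxy)phenoxy]-3-[4-(benzyloxy)phenyl]propane-1,2-diol
Conditions: (R,R)-(salen)Co(III)OAc (2 mol %; the racemic complex serves equally), H2O (3 equiv), THF, rt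
Reagents that add atoms: water O
Why: Co(salen)-catalysed epoxide hydrolysis (Jacobsen hydrolysis catalyst) delivers water to the terminal CH2 under neutral conditions, so neither stereocentre is touched and the electron-rich arene does not cyclise.

**Step 5**
Reactants: 6 (2R,3R)-3-[3,5-bis(benzyloxy)phenoxy]-3-[4-(benzyloxy)phenyl]propane-1,2-diol
Product: 7 (2S,3R)-3-[3,5-bis(benzyloxy)phenoxy]-3-[4-(benzyloxy)phenyl]-2-hydroxypropanal
Conditions: TEMPO (10 mol %), PhI(OAc)2 (1.05 equiv), NaHCO3, CH2Cl2, 0 °C→rt; used crude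
Reagents that add atoms: none
Why: TEMPO/PhI(OAc)2 oxidation is selective for the primary alcohol over the secondary one, giving the α-hydroxy aldehyde with both centres unchanged (the descriptor change at C2 is only a priority change).

**Step 6**
Reactants: 7 (2S,3R)-3-[3,5-bis(benzyloxy)phenoxy]-3-[4-(benzyloxy)phenyl]-2-hydroxypropanal; 5 (2R)-2-{(R)-[3,5-bis(benzyloxy)phenoxy][4-(benzyloxy)phenyl]methyl}oxirane
Product: 10 hexa-O-benzyl-[epiafzelechin-(4β→8)-epiafzelechin] (5,7,4′-tri-O-benzyl on each unit), via 5,7,4′-tri-O-benzyl-epiafzelechin 8 (not isolated), via 4-hydroxy-5,7,4′-tri-O-benzyl-epiafzelechin 9 (not isolated)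
Conditions: 5 (3 equiv), AuCl3 (5 mol %), AgOTf (15 mol %), CH2Cl2, 0 °C→rt, 1 h; then −40 °C, 7 added over 1 h, →0 °C
Reagents that add atoms: none
Why: Proposed new method: the Au(III)/AgOTf Lewis acid first closes the bottom pyran ring by 6-endo Friedel–Crafts opening of the terminal epoxide of 5 at CH2 (known Au(III) epoxide–arene cycloalkylation of such aryl ethers to flavan-3-ols, stereocentres untouched, giving 8), then activates aldehyde 7 for intramolecular Friedel–Crafts hydroxyalkylation (middle pyran ring, 9), whose doubly oxygen-stabilised benzylic 4-OH ionises and is trapped by C8 of 8 anti to the 2-aryl and 3-OH groups, setting C4 as 4β (3,4-trans); the closest known reactions are Au(III)-catalysed epoxide–arene cyclisation and Lewis-acid couplings of C4-oxygenated flavan-3-ols with flavan-3-ol nucleophiles.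

**Step 7**
Reactants: 11 1-[4-(benzyloxy)-2-hydroxyphenyl]ethan-1-one; 1 4-(benzyloxy)benzaldehyde
Product: 12 rac-7-(benzyloxy)-2-[4-(benzyloxy)phenyl]chroman-4-one
Conditions: pyrrolidine (0.5 equiv), EtOH, reflux
Reagents that add atoms: none
Why: amine-mediated Claisen–Schmidt condensation followed by intramolecular oxa-Michael addition of the 2′-phenol (Kabbe-type flavanone synthesis) closes the pyranone ring; the product is racemic at C2.

**Step 8**
Reactants: 12 rac-7-(benzyloxy)-2-[4-(benzyloxy)phenyl]chroman-4-one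
Product: 13 (2S,4S)-7-(benzyloxy)-2-[4-(benzyloxy)phenyl]chroman-4-ol (2,4-cis)
Conditions: RuCl[(S,S)-TsDPEN](p-cymene) (1 mol %), HCO2H/Et3N (5:2), CH2Cl2, rt, stopped at about 50 % conversion
Reagents that add atoms: none
Why: Noyori asymmetric transfer hydrogenation run as a kinetic resolution: the (S,S)-catalyst reduces (2S)-12 much faster, delivering hydride anti to the 2-aryl group, which selects C2 (S) and gives the cis 4S alcohol (C4 is ionised later).

**Step 9**
Reactants: 13 (2S,4S)-7-(benzyloxy)-2-[4-(benzyloxy)phenyl]chroman-4-ol; 10 hexa-O-benzyl-[epiafzelechin-(4β→8)-epiafzelechin]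
Product: 14 octa-O-benzyl-[(2S)-7,4′-dihydroxyflavan-(4β→8)-epiafzelechin-(4β→8)-epiafzelechin]
Conditions: 10 (1.2 equiv), TMSOTf (0.2 equiv), CH2Cl2, −40 °C
Reagents that add atoms: none
Why: SN1 Friedel–Crafts alkylation (flavan-4-ol/proanthocyanidin-type coupling): the 7-alkoxy-stabilised flavan-4-yl cation is attacked by C8 of the upper unit of 10 (the only free position flanked by a single benzyloxy group) anti to the 2-aryl group, giving the 2,4-trans (4β, 4R) linkage.

**Step 10**
Reactants: 14 octa-O-benzyl-[(2S)-7,4′-dihydroxyflavan-(4β→8)-epiafzelechin-(4β→8)-epiafzelechin]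
Product: 15 (2S)-7,4′-dihydroxyflavan-(4β→8)-epiafzelechin-(4β→8)-epiafzelechin (CNP0257624.1)
Conditions: H2 (1 atm), 20 % Pd(OH)2/C, THF/MeOH/H2O (20:1:1), rt
Reagents that add atoms: none
Why: hydrogenolysis over Pearlman's catalyst removes all eight benzyl ethers under neutral conditions without touching the cyclic benzylic C–O bonds, the interflavan C–C bonds or any stereocentre.

**Compound list**
1 | 4-(benzyloxy)benzaldehyde | O=Cc1ccc(OCc2ccccc2)cc1 | starting material
2 | rac-1-[4-(benzyloxy)phenyl]prop-2-en-1-ol | OC(C=C)c1ccc(OCc2ccccc2)cc1 | intermediate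
3 | (S)-[4-(benzyloxy)phenyl][(2R)-oxiran-2-yl]methanol | O[C@@H](c1ccc(OCc2ccccc2)cc1)[C@H]1CO1 | intermediate
4 | 3,5-bis(benzyloxy)phenol | Oc1cc(OCc2ccccc2)cc(OCc2ccccc2)c1 | starting material
5 | (2R)-2-{(R)-[3,5-bis(benzyloxy)phenoxy][4-(benzyloxy)phenyl]methyl}oxirane | c1c(OCc2ccccc2)cc(OCc2ccccc2)cc1O[C@H](c1ccc(OCc2ccccc2)cc1)[C@H]1CO1 | intermediate
6 | (2R,3R)-3-[3,5-bis(benzyloxy)phenoxy]-3-[4-(benzyloxy)phenyl]propane-1,2-diol | c1c(OCc2ccccc2)cc(OCc2ccccc2)cc1O[C@H](c1ccc(OCc2ccccc2)cc1)[C@H](O)CO | intermediate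
7 | (2S,3R)-3-[3,5-bis(benzyloxy)phenoxy]-3-[4-(benzyloxy)phenyl]-2-hydroxypropanal | c1c(OCc2ccccc2)cc(OCc2ccccc2)cc1O[C@H](c1ccc(OCc2ccccc2)cc1)[C@H](O)C=O | intermediate
8 | (2R,3R)-5,7-bis(benzyloxy)-2-[4-(benzyloxy)phenyl]chroman-3-ol (5,7,4′-tri-O-benzyl-epiafzelechin) | c1c(OCc3ccccc3)cc(OCc3ccccc3)c2c1O[C@H](c1ccc(OCc3ccccc3)cc1)[C@H](O)C2 | intermediate
9 | (2R,3R)-5,7-bis(benzyloxy)-2-[4-(benzyloxy)phenyl]chroman-3,4-diol (4-hydroxy-5,7,4′-tri-O-benzyl-epiafzelechin, C4 epimers, C4 left open in the SMILES) | c1c(OCc3ccccc3)cc(OCc3ccccc3)c2c1O[C@H](c1ccc(OCc3ccccc3)cc1)[C@H](O)C2O | intermediate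
10 | hexa-O-benzyl-[epiafzelechin-(4β→8)-epiafzelechin] | c1c(OCc3ccccc3)cc(OCc3ccccc3)c2c1O[C@H](c1ccc(OCc3ccccc3)cc1)[C@H](O)[C@H]2c1c(OCc3ccccc3)cc(OCc3ccccc3)c2c1O[C@H](c1ccc(OCc3ccccc3)cc1)[C@H](O)C2 | intermediate
11 | 1-[4-(benzyloxy)-2-hydroxyphenyl]ethan-1-one | CC(=O)c1ccc(OCc2ccccc2)cc1O | starting material
12 | rac-7-(benzyloxy)-2-[4-(benzyloxy)phenyl]chroman-4-one | O=C1CC(c2ccc(OCc3ccccc3)cc2)Oc2cc(OCc3ccccc3)ccc12 | intermediate
13 | (2S,4S)-7-(benzyloxy)-2-[4-(benzyloxy)phenyl]chroman-4-ol | O(Cc1ccccc1)c1ccc([C@@H]2C[C@H](O)c3ccc(OCc4ccccc4)cc3O2)cc1 | intermediate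
14 | octa-O-benzyl-[(2S)-7,4′-dihydroxyflavan-(4β→8)-epiafzelechin-(4β→8)-epiafzelechin] | C(c5ccccc5)Oc1ccc([C@@H]2C[C@@H](c3c(OCc5ccccc5)cc(OCc5ccccc5)c4c3O[C@H](c3ccc(OCc5ccccc5)cc3)[C@H](O)[C@H]4c3c(OCc5ccccc5)cc(OCc5ccccc5)c4c3O[C@H](c3ccc(OCc5ccccc5)cc3)[C@H](O)C4)c3ccc(OCc5ccccc5)cc3O2)cc1 | intermediate
15 | (2S)-7,4′-dihydroxyflavan-(4β→8)-epiafzelechin-(4β→8)-epiafzelechin (CNP0257624.1) | Oc1ccc([C@@H]2C[C@@H](c3c(O)cc(O)c4c3O[C@H](c3ccc(O)cc3)[C@H](O)[C@H]4c3c(O)cc(O)c4c3O[C@H](c3ccc(O)cc3)[C@H](O)C4)c3ccc(O)cc3O2)cc1 | target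

**Step count**
Total: 10 steps. Longest linear sequence: 8 steps (1 → 2 → 3 → 4 → 5 → 6 → 9 → 10).

**Three steps most likely to fail**

Step 6 (key step). The aldehyde-derived cation may be captured by its own arene or by 10 instead of by 8, giving oligomers, and the benzylic aryl ether may ionise under the Lewis acid. The excess of 5 and slow addition of 7 are meant to limit the first; surplus 8 is recovered by chromatography. The fallback sets out from 7 (together with 5) and comes back at 10. Aldehyde 7 is cyclised on its own with the same catalyst in CH2Cl2 containing 2-ethoxyethanol (10 equiv), so that the C4 cation is intercepted as the storable 4β-(2-ethoxyethoxy)-5,7,4′-tri-O-benzyl-epiafzelechin F1. Separately 5 is cyclised and 8 is isolated. F1 is then coupled with 8 (4 equiv) under TMSOTf at −78 °C in a conventional electrophile/nucleophile union to give 10.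

Step 5. The α-hydroxy-β-aryloxy aldehyde 7 can over-oxidise, dimerise or lose phenoxide by β-elimination. The fallback sets out from 5 and comes back at 10. All of 5 is cyclised with AuCl3/AgOTf and 8 is isolated. Part of 8 is oxidised at the benzylic C4–H with DDQ in CH2Cl2/MeOH to 4β-methoxy-5,7,4′-tri-O-benzyl-epiafzelechin F2, so the electrophilic oxidation level is introduced late on the closed ring instead of being carried in an acyclic aldehyde. F2 is coupled with excess 8 (TMSOTf, −78 °C) to give 10.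

Step 9. The cation can attack a C6 position of 10, and the 2,4-trans:cis ratio of a 3-unsubstituted flavanyl cation may be modest. The fallback sets out from 7 (together with 13 and 5) and comes back at 14, using orthogonal activation with the top unit installed on a monomer. Aldehyde 7 is cyclised in the presence of 4-methylbenzenethiol and catalytic BF3·OEt2 to 4β-(4-methylphenylsulfanyl)-5,7,4′-tri-O-benzyl-epiafzelechin F3. F3 (3 equiv) is alkylated at its C8 by 13 under TMSOTf at −78 °C; the thioether is inert to the hard acid, and this gives (2S)-7,4′-bis(benzyloxy)flavan-(4β→8)-[4β-(4-methylphenylsulfanyl)-5,7,4′-tri-O-benzyl-epiafzelechin] F4. The thioether of F4 is then activated with AgOTf in the presence of excess 8 (made from 5 by Au catalysis) to form the second interflavan bond and give 14.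

**Further compounds**
F1 | step 6 | 4β-(2-ethoxyethoxy)-5,7,4′-tri-O-benzyl-epiafzelechin | c1c(OCc3ccccc3)cc(OCc3ccccc3)c2c1O[C@H](c1ccc(OCc3ccccc3)cc1)[C@H](O)[C@H]2OCCOCC
F2 | step 5 | 4β-methoxy-5,7,4′-tri-O-benzyl-epiafzelechin | c1c(OCc3ccccc3)cc(OCc3ccccc3)c2c1O[C@H](c1ccc(OCc3ccccc3)cc1)[C@H](O)[C@H]2OC
F3 | step 9 | 4β-(4-methylphenylsulfanyl)-5,7,4′-tri-O-benzyl-epiafzelechin | c1c(OCc3ccccc3)cc(OCc3ccccc3)c2c1O[C@H](c1ccc(OCc3ccccc3)cc1)[C@H](O)[C@H]2Sc1ccc(C)cc1
F4 | step 9 | (2S)-7,4′-bis(benzyloxy)flavan-(4β→8)-[4β-(4-methylphenylsulfanyl)-5,7,4′-tri-O-benzyl-epiafzelechin] | C(c5ccccc5)Oc1ccc([C@@H]2C[C@@H](c3c(OCc5ccccc5)cc(OCc5ccccc5)c4c3O[C@H](c3ccc(OCc5ccccc5)cc3)[C@H](O)[C@H]4Sc3ccc(C)cc3)c3ccc(OCc5ccccc5)cc3O2)cc1
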